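**Plan**
- Retrosynthetic cuts, in order: the O–benzyl bond (protecting group), C2–CH3 (enolate methylation), then the C4–C4a aryl–alkyl bond while C1 and C4 are rejoined. This contracts the six-membered ketone ring (C1, C2, C3, C4, C4a, C8a) to the four-membered ring of a 1,2-diaryl-3-methylcyclobutanol. Last, C1–aryl (Grignard addition) and C4–aryl (α-arylation) lead back to 3-methylcyclobutanone.
- Forward: desymmetrizing enolization of 3-methylcyclobutanone, α-arylation with the dimethoxyphenyl group, addition of the (benzyloxy)methoxyphenyl Grignard reagent, anodic ring expansion of the cyclobutanol by two atoms to the 4-aryl-1-tetralone, C2 methylation, debenzylation.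
- Enabling feature: C1 (aryl ketone carbon) and C4 (diaryl methine) are both benzylic and 1,4-related, so a C1–C4 bond in a cyclobutanol is strained and doubly benzylic. C4a is an arene CH ortho to C8a and para to the C7 oxygen, placed to accept the C4 radical or cation.
- Stereochemistry: C3 comes from selection between enantiotopic α-protons by a chiral lithium amide. C4 is set in the ring-closing event (aryl trans to the C3 methyl). C2 is set by enolate methylation anti to the C3 methyl, backed by equilibration to the all-trans isomer.

Key step: step 5

Assumption: lithium bis(1-phenylethyl)amide is taken as the enantiomer that gives the (R)-enolate of 3-methylcyclobutanone; the sense of induction is to be established on the first run. 3-Methylcyclobutan-1-one is taken as a commercial building block.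

**Step 1**
Reactants: 1 5-bromo-2-methoxyphenol; 2 benzyl bromide
Product: 3 2-(benzyloxy)-4-bromo-1-methoxybenzene
Conditions: BnBr, K2CO3, DMF, rt
Reagents that add atoms: benzyl bromide, BrCc1ccccc1
Why: Williamson ether synthesis (SN2 of the phenoxide on benzyl bromide) masks the phenol for the organometallic and oxidative steps and keeps the ring position para to this oxygen activated.

**Step 2**
Reactants: 4 3-methylcyclobutan-1-one; 5 chlorotriethylsilane
Product: 7 (R)-triethyl[(3-methylcyclobut-1-en-1-yl)oxy]silane, via lithium (R)-enolate 6 (not isolated)
Conditions: C2-symmetric bis(1-phenylethyl)amine (its enantiomer chosen for the drawn configuration of 6), n-BuLi, THF, −78 to 0 °C; then TESCl and 4 (in situ quench), THF, −100 °C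
Reagents that add atoms: chlorotriethylsilane, CC[Si](Cl)(CC)CC
Why: Enantioselective deprotonation of a prochiral ketone by a C2-symmetric chiral lithium amide with in situ silyl trapping (a desymmetrization precedented for 3-substituted cyclobutanones) removes one of the two enantiotopic α-protons, which makes C3 a stereocentre and stores the choice as the regiochemistry of the enol ether.

**Step 3**
Reactants: 7 (R)-triethyl[(3-methylcyclobut-1-en-1-yl)oxy]silane; 8 4-bromo-1,2-dimethoxybenzene
Product: 10 (2R,3R)-2-(3,4-dimethoxyphenyl)-3-methylcyclobutan-1-one, via tributyltin enolate 9 (not isolated)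
Conditions: Pd(OAc)2 (3 mol%), P(t-Bu)3 (6 mol%), Bu3SnF (1.1 equiv), toluene, 60 °C
Reagents that add atoms: 4-bromo-1,2-dimethoxybenzene, COc1ccc(Br)cc1OC
Why: Palladium-catalysed α-arylation of a silyl enol ether through its tin enolate takes place at the enol carbon without free-enolate equilibration, so the C3 configuration is kept, and the aryl group settles trans to the methyl group at the epimerizable C2 (a centre that is erased again in step 5).

**Step 4**
Reactants: 3 2-(benzyloxy)-4-bromo-1-methoxybenzene; 10 (2R,3R)-2-(3,4-dimethoxyphenyl)-3-methylcyclobutan-1-one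
Product: 12 (1R,2R,3R)-1-[3-(benzyloxy)-4-methoxyphenyl]-2-(3,4-dimethoxyphenyl)-3-methylcyclobutan-1-ol, via arylmagnesium bromide 11 (not isolated)
Conditions: 3, Mg, THF, 40 °C; then 10, LaCl3·2LiCl, THF, −78 to 0 °C; aq NH4Cl
Reagents that add atoms: 2-(benzyloxy)-4-bromo-1-methoxybenzene (as its Grignard reagent), COc1ccc(Br)cc1OCc1ccccc1
Why: Grignard 1,2-addition to the strained, highly electrophilic cyclobutanone, with the lanthanum salt suppressing enolization of the α-aryl ketone, should occur anti to the C2 aryl group; the carbinol configuration is of no consequence because C1 becomes the carbonyl carbon.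

**Step 5**
Reactants: 12 (1R,2R,3R)-1-[3-(benzyloxy)-4-methoxyphenyl]-2-(3,4-dimethoxyphenyl)-3-methylcyclobutan-1-ol
Product: 13 (3R,4R)-7-(benzyloxy)-4-(3,4-dimethoxyphenyl)-6-methoxy-3-methyl-3,4-dihydronaphthalen-1(2H)-one
Conditions: graphite anode, Pt cathode, undivided cell, constant current (ca. 2.2 F/mol), n-Bu4NPF6, 2,6-lutidine, HFIP/CH2Cl2 (1:4), rt
Reagents that add atoms: none
Why: Anodic one-electron oxidation of the electron-rich 1,2-diarylcyclobutanol gives an arene radical cation in which the strained, doubly benzylic C1–C2 bond breaks with loss of the O–H proton to lutidine (β-scission), leaving the aryl ketone and a 3,4-dimethoxybenzylic radical at the future C4; this radical, or the benzylic cation formed from it by a second anodic electron transfer, attacks the aroyl ring at the CH ortho to the new carbonyl group and para to the benzyloxy group, and loss of a proton restores the arene while the cathode turns the two protons into H2. The closest known reaction type is the oxidative (silver-, manganese- or cerium-mediated, or electrochemical) ring expansion of 1-arylcyclobutanols to 1-tetralones by alkoxy-radical β-scission and cyclization onto the arene. The six-membered ketone ring is closed by ortho attack on the arene (formally 6-endo with respect to the ipso–ortho bond, a Friedel–Crafts or homolytic aromatic substitution closure), so that the four cyclobutane carbons and two arene carbons become the tetralone ring. The new C4 stereocentre is controlled by the untouched C3 methyl stereocentre: in the half-chair transition state the C3 methyl and the C4 aryl group both lie pseudo-equatorial, which should give the 3,4-trans isomer. The step needs cleavage of C1–C2 and not C1–C4 (secured by the dimethoxyphenyl group on C2), closure at the arene carbon para to OBn and not at the crowded carbon between C=O and OBn or at the ipso carbon (secured by the para oxygen and by the preference for six-membered over spiro five-membered closure), and oxidation of the substrate in preference to the product (secured by the strain-driven fragmentation open only to the cyclobutanol and by charge control).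

**Step 6**
Reactants: 13 (3R,4R)-7-(benzyloxy)-4-(3,4-dimethoxyphenyl)-6-methoxy-3-methyl-3,4-dihydronaphthalen-1(2H)-one; 14 iodomethane
Product: 16 (2R,3S,4R)-7-(benzyloxy)-4-(3,4-dimethoxyphenyl)-6-methoxy-2,3-dimethyl-3,4-dihydronaphthalen-1(2H)-one, via lithium enolate 15 (not isolated)
Conditions: LiHMDS, THF, −78 °C; MeI, −78 to −40 °C; then cat. NaOMe, MeOH, rt
Reagents that add atoms: iodomethane, CI
Why: Lithium enolate formation at the only enolizable position and SN2 methylation anti to the neighbouring C3 methyl group (as in the trans-selective alkylation of 3-substituted cyclohexanone enolates) should set C2, and the methoxide equilibration converges any cis epimer on the all-trans, all-equatorial isomer.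

**Step 7**
Reactants: 16 (2R,3S,4R)-7-(benzyloxy)-4-(3,4-dimethoxyphenyl)-6-methoxy-2,3-dimethyl-3,4-dihydronaphthalen-1(2H)-one
Product: 17 epischisandrone, (2R,3S,4R)-4-(3,4-dimethoxyphenyl)-7-hydroxy-6-methoxy-2,3-dimethyl-3,4-dihydronaphthalen-1(2H)-one
Conditions: H2 (1 atm), Pd/C (10% palladium on carbon), EtOAc, rt
Reagents that add atoms: none
Why: Hydrogenolysis of the benzyl aryl ether under neutral conditions frees the phenol without touching the electron-rich aryl ketone, the methyl ethers or the three stereocentres.

**Compound list**
1 | 5-bromo-2-methoxyphenol | COc1ccc(Br)cc1O | starting material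
2 | benzyl bromide | BrCc1ccccc1 | starting material
3 | 2-(benzyloxy)-4-bromo-1-methoxybenzene | COc1ccc(Br)cc1OCc1ccccc1 | intermediate
4 | 3-methylcyclobutan-1-one | CC1CC(=O)C1 | starting material
5 | chlorotriethylsilane | CC[Si](Cl)(CC)CC | starting material
6 | lithium (R)-3-methylcyclobut-1-en-1-olate (not isolated) | [Li]OC1=C[C@H](C)C1 | intermediate
7 | (R)-triethyl[(3-methylcyclobut-1-en-1-yl)oxy]silane | CC[Si](CC)(CC)OC1=C[C@H](C)C1 | intermediate
8 | 4-bromo-1,2-dimethoxybenzene | COc1ccc(Br)cc1OC | starting material
9 | tributyl{[(3R)-3-methylcyclobut-1-en-1-yl]oxy}stannane (not isolated) | CCCC[Sn](CCCC)(CCCC)OC1=C[C@H](C)C1 | intermediate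
10 | (2R,3R)-2-(3,4-dimethoxyphenyl)-3-methylcyclobutan-1-one (aryl trans to methyl) | O=C1C[C@@H](C)[C@@H]1c1ccc(OC)c(OC)c1 | intermediate
11 | [3-(benzyloxy)-4-methoxyphenyl]magnesium bromide (not isolated) | COc1ccc([Mg]Br)cc1OCc1ccccc1 | intermediate
12 | (1R,2R,3R)-1-[3-(benzyloxy)-4-methoxyphenyl]-2-(3,4-dimethoxyphenyl)-3-methylcyclobutan-1-ol (OH cis to the C2 aryl group, methyl trans to it) | O[C@]1(c2ccc(OC)c(OCc3ccccc3)c2)C[C@@H](C)[C@@H]1c1ccc(OC)c(OC)c1 | intermediate
13 | (3R,4R)-7-(benzyloxy)-4-(3,4-dimethoxyphenyl)-6-methoxy-3-methyl-3,4-dihydronaphthalen-1(2H)-one (3,4-trans) | COc1cc2c(cc1OCc1ccccc1)C(=O)C[C@@H](C)[C@@H]2c1ccc(OC)c(OC)c1 | intermediate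
14 | iodomethane | CI | starting material
15 | lithium enolate of 13 (C1–OLi, C1=C2; C3 and C4 unchanged; not isolated) | COc1cc2c(cc1OCc1ccccc1)C(O[Li])=C[C@@H](C)[C@@H]2c1ccc(OC)c(OC)c1 | intermediate
16 | (2R,3S,4R)-7-(benzyloxy)-4-(3,4-dimethoxyphenyl)-6-methoxy-2,3-dimethyl-3,4-dihydronaphthalen-1(2H)-one (all-trans) | COc1cc2c(cc1OCc1ccccc1)C(=O)[C@H](C)[C@@H](C)[C@@H]2c1ccc(OC)c(OC)c1 | intermediate
17 | epischisandrone, (2R,3S,4R)-4-(3,4-dimethoxyphenyl)-7-hydroxy-6-methoxy-2,3-dimethyl-3,4-dihydronaphthalen-1(2H)-one | COc1cc2c(cc1O)C(=O)[C@H](C)[C@@H](C)[C@@H]2c1ccc(OC)c(OC)c1 | target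

**Step count**
Total steps: 7. Longest linear sequence: 6 steps (4 to 17, steps 2 to 7); step 1 prepares the aryl bromide for the convergent step 4.

**Steps most likely to fail**

Step 5. After ring opening the benzylic cation may lose a proton toward C3 (which would also erase the C3 stereocentre) or be captured by the medium faster than it closes onto the acyl-deactivated ring. The product may also be oxidized further at the anode, and facial selectivity at C4 may be incomplete. The fallback sets out from 12 and separates ring opening from ring closure. Photocatalytic proton-coupled electron transfer ([Ir(dF(CF3)ppy)2(5,5'-d(CF3)bpy)]PF6, 2,4,6-collidine, thiophenol, CH2Cl2, blue light) should trigger the same C1–C2 β-scission, with the benzylic radical reduced by the thiol. This redox-neutral isomerization would give (S)-1-[3-(benzyloxy)-4-methoxyphenyl]-4-(3,4-dimethoxyphenyl)-3-methylbutan-1-one F1. The C4–C4a bond is then closed by benzylic hydride abstraction and Friedel–Crafts alkylation (DDQ, TFA, CH2Cl2, 0 °C), as practised for aryltetralin lignans, and the route is rejoined at 13.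

Step 2. Discrimination between the two enantiotopic α-protons may be incomplete, or proton exchange between enolate and ketone before silylation may lower the enantiomeric purity. The fallback sets out from 4 and replaces asymmetric deprotonation by resolution. LDA and TESCl in THF at −78 °C give, by way of racemic lithium 3-methylcyclobut-1-en-1-olate F2, racemic triethyl[(3-methylcyclobut-1-en-1-yl)oxy]silane F3. Arylation under the conditions of step 3, by way of racemic tributyl[(3-methylcyclobut-1-en-1-yl)oxy]stannane F4, gives racemic trans-2-(3,4-dimethoxyphenyl)-3-methylcyclobutan-1-one F5. Preparative chromatography on a chiral stationary phase then separates the enantiomers, and the (2R,3R) enantiomer rejoins the route at 10.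

Step 3. The strained ketone may self-condense, proton transfer between the tin enolate and the ketone may scramble the enolate regiochemistry (and with it the C3 configuration), a second arylation may occur at the more acidic α-aryl position, or the silyloxycyclobutene may ring-open thermally. The fallback sets out from 7 and switches from cross-coupling of an enolate to electrophilic aryl transfer from hypervalent iodine. The reagent (3,4-dimethoxyphenyl)(2,4,6-trimethylphenyl)iodonium trifluoromethanesulfonate F6 is made in one operation from 1,2-dimethoxybenzene, iodomesitylene diacetate and TfOH. With Cu(OTf)2 (10 mol%) and 2,6-di-tert-butylpyridine in CH2Cl2 at rt, the enol ether reacts directly as a π-nucleophile at its enol carbon, no free enolate is formed, and the route is rejoined at 10.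

**Further compounds**
F1 | step 5 | (S)-1-[3-(benzyloxy)-4-methoxyphenyl]-4-(3,4-dimethoxyphenyl)-3-methylbutan-1-one | COc1ccc(C[C@H](C)CC(=O)c2ccc(OC)c(OCc3ccccc3)c2)cc1OC
F2 | step 2 | racemic lithium 3-methylcyclobut-1-en-1-olate | [Li]OC1=CC(C)C1
F3 | step 2 | racemic triethyl[(3-methylcyclobut-1-en-1-yl)oxy]silane | CC[Si](CC)(CC)OC1=CC(C)C1
F4 | step 2 | racemic tributyl[(3-methylcyclobut-1-en-1-yl)oxy]stannane | CCCC[Sn](CCCC)(CCCC)OC1=CC(C)C1
F5 | step 2 | racemic trans-2-(3,4-dimethoxyphenyl)-3-methylcyclobutan-1-one | O=C1CC(C)C1c1ccc(OC)c(OC)c1
F6 | step 3 | (3,4-dimethoxyphenyl)(2,4,6-trimethylphenyl)iodonium trifluoromethanesulfonate | COc1ccc([I+]c2c(C)cc(C)cc2C)cc1OC.[O-]S(=O)(=O)C(F)(F)F
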